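**Retrosynthetic overview**
1. The methylene bridge is cut between its CH2 and ring B (the methoxy ring). Ring A (the trihydroxy ring) arrives as an ortho-quinone methide released from Mannich base 16, and ring B as the nucleophilic monomer 13.
2. Monomer 13 comes from ketone 12 by cleaving the one methyl ether that lies between the propionyl group and the C-methyl.
3. The strategy rests on ring B: the ring carbon bearing the propionyl group and the adjacent hydroxyl-bearing carbon (the one next to the bridge carbon) form an ortho-hydroxyaryl ketone pair. Both substituents are installed in one operation on the two aryne carbons of 10 (from silyl triflate 8) by propionic acid 9.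
4. Silyl triflate 8 is built from 2,6-dimethoxytoluene 1 by C–H borylation/oxidation, bromination and a retro-Brook/triflation sequence. Ring A ketone 15 comes from 2,4,6-trihydroxytoluene 14 by Friedel–Crafts propionylation.
5. No ring is formed anywhere in the route; both benzene rings are bought and only substituted.

Key step: step 4

Remark: the target has no stereocentre, so no step has to control configuration.

**Step 1**
Reactants: 1 2,6-dimethoxytoluene
Product: 3 3,5-dimethoxy-4-methylphenol, via arylboronic pinacol ester 2 (not isolated)
Conditions: [Ir(OMe)(cod)]2 (1.5 mol%), dtbpy (3 mol%), B2pin2 (1.0 equiv), THF, 80 °C; then KHSO5 (as 2KHSO5·KHSO4·K2SO4), acetone/H2O, 0 °C to rt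
Reagents that add atoms: bis(pinacolato)diboron, CC1(C)OB(OC1(C)C)B1OC(C)(C)C(C)(C)O1 (boryl group of 2); potassium peroxymonosulfate KHSO5, [K+].[O-]S(=O)(=O)OO (phenol oxygen of 3)
Why: Sterically governed iridium-catalysed C–H borylation should take the only ring C–H that has no ortho substituent (para to the methyl group), and ipso-oxidation of the boronate in the same flask should give the phenol (one-pot C–H borylation/oxidation).

**Step 2**
Reactants: 3 3,5-dimethoxy-4-methylphenol
Product: 4 2-bromo-3,5-dimethoxy-4-methylphenol
Conditions: NBS (1.0 equiv), CH2Cl2, −78 to 0 °C, dark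
Reagents that add atoms: N-bromosuccinimide, O=C1CCC(=O)N1Br
Why: Electrophilic aromatic bromination, in which the two open ring positions are equivalent by symmetry and each is ortho to the hydroxyl, so one equivalent of NBS at low temperature should stop at the monobromide because the first bromine hinders and deactivates the ring.

**Step 3**
Reactants: 4 2-bromo-3,5-dimethoxy-4-methylphenol
Product: 8 3,5-dimethoxy-4-methyl-2-(trimethylsilyl)phenyl trifluoromethanesulfonate, via aryl trimethylsilyl ether 5 (not isolated), via aryllithium 6 (not isolated), via lithium 2-silylphenoxide 7 (not isolated)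
Conditions: HMDS, THF, 70 °C, then evaporate; n-BuLi, THF, −100 to −80 °C; Tf2O, −100 to −78 °C
Reagents that add atoms: hexamethyldisilazane, C[Si](C)(C)N[Si](C)(C)C; trifluoromethanesulfonic anhydride, O=S(=O)(OS(=O)(=O)C(F)(F)F)C(F)(F)F
Why: O-silylation, bromine–lithium exchange and a 1,3 O-to-C silyl shift (retro-Brook rearrangement) driven by formation of the lithium phenoxide, which is sulfonylated in the same flask, is the standard one-pot route from 2-bromophenols to 2-(trimethylsilyl)aryl triflates.

**Step 4**
Reactants: 8 3,5-dimethoxy-4-methyl-2-(trimethylsilyl)phenyl trifluoromethanesulfonate; 9 propionic acid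
Product: 12 1-(6-hydroxy-2,4-dimethoxy-3-methylphenyl)propan-1-one, via aryne 10 (not isolated), via ortho-cesioaryl propanoate 11 (not isolated)
Conditions: 8 (1.5 equiv), 9 (1.0 equiv), CsF (4 equiv), THF (0.02 M), sealed tube, 125 °C; then aq. NH4Cl
Reagents that add atoms: none
Why: Fluoride attacks silicon in 8 and triflate leaves to give aryne 10; propionate (from 9 and CsF) adds through oxygen to the aryne carbon remote from the methoxyl, which places the charge of aryl anion 11 on the carbon flanked by that methoxyl and the new ester oxygen. The anion then attacks the neighbouring ester carbonyl through a four-membered transition structure (anionic Fries-type 1,3 O-to-C acyl shift), so the C–O bond of the acid is broken and the phenoxide of 12 results, with the aryl–O and aryl–C(=O) bonds on adjacent ring carbons. The closest known reaction type is the fluoride-mediated insertion of arynes into the C–O bond of carboxylic acids, which gives ortho-hydroxyaryl ketones with aliphatic acids and with 3-alkoxy-substituted arynes. No ring is closed and no stereocentre is formed. The step needs regioselective addition across the aryne, which the inductively withdrawing methoxyl beside the triple bond should secure, because the distal carbon is the unhindered one and the developing negative charge is stabilised next to oxygen. It also needs the acyl shift to outrun protonation of 11, for which the high dilution, the aprotic medium and the acid as limiting reagent are chosen.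

**Step 5**
Reactants: 12 1-(6-hydroxy-2,4-dimethoxy-3-methylphenyl)propan-1-one
Product: 13 1-(2,6-dihydroxy-4-methoxy-3-methylphenyl)propan-1-one
Conditions: BCl3 (3 equiv), CH2Cl2, −78 °C to rt; then H2O
Reagents that add atoms: none
Why: Chelation-assisted Lewis-acid ether cleavage, in which the methoxyl squeezed between the ketone and the C-methyl is twisted out of conjugation and lies next to the boron-bound carbonyl, so chloride should remove its methyl group in preference to that of the para methoxyl, which is conjugated with the ketone.

**Step 6**
Reactants: 14 2,4,6-trihydroxytoluene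
Product: 15 1-(2,4,6-trihydroxy-3-methylphenyl)propan-1-one
Conditions: EtCOCl (1.05 equiv), AlCl3 (4 equiv), CH2Cl2/MeNO2, 0 °C to rt; then ice/1 M HCl
Reagents that add atoms: propionyl chloride, CCC(=O)Cl
Why: Friedel–Crafts acylation, in which the two free ring positions are equivalent and the first acyl group deactivates the ring toward a second acylation.

**Step 7**
Reactants: 15 1-(2,4,6-trihydroxy-3-methylphenyl)propan-1-one
Product: 16 1-[3-[(dimethylamino)methyl]-2,4,6-trihydroxy-5-methylphenyl]propan-1-one
Conditions: 37% aq. CH2O and 40% aq. Me2NH (premixed, 1.5 equiv each), EtOH, 0 °C to rt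
Reagents that add atoms: formaldehyde, C=O; dimethylamine, CNC
Why: Mannich aminomethylation of the single free ring position, which lies between two hydroxyls, should be fast with the premixed iminium source in excess, and the product is expected to separate as its zwitterion before it can alkylate unreacted 15.

**Step 8**
Reactants: 16 1-[3-[(dimethylamino)methyl]-2,4,6-trihydroxy-5-methylphenyl]propan-1-one; 13 1-(2,6-dihydroxy-4-methoxy-3-methylphenyl)propan-1-one
Product: 18 1-[3-[(2,4-dihydroxy-6-methoxy-5-methyl-3-propanoylphenyl)methyl]-2,4,6-trihydroxy-5-methylphenyl]propan-1-one, via ortho-quinone methide 17 (not isolated)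
Conditions: 16 (1.2 equiv), 1,4-dioxane, 100 °C, N2 stream; then 1 M HCl
Reagents that add atoms: none
Why: Thermal loss of dimethylamine from the zwitterionic Mannich base should give ortho-quinone methide 17, to which the only free position of ring B in 13 (ortho to a hydroxyl, ortho to the methoxyl, para to the other hydroxyl) adds in a Michael-type Friedel–Crafts alkylation that rearomatises both rings.

**Compound list**
1 | 2,6-dimethoxytoluene | COc1cccc(OC)c1C | starting material
2 | 2-(3,5-dimethoxy-4-methylphenyl)-4,4,5,5-tetramethyl-1,3,2-dioxaborolane | COc1cc(B2OC(C)(C)C(C)(C)O2)cc(OC)c1C | intermediate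
3 | 3,5-dimethoxy-4-methylphenol | COc1cc(O)cc(OC)c1C | intermediate
4 | 2-bromo-3,5-dimethoxy-4-methylphenol | COc1cc(O)c(Br)c(OC)c1C | intermediate
5 | (2-bromo-3,5-dimethoxy-4-methylphenoxy)trimethylsilane | COc1cc(O[Si](C)(C)C)c(Br)c(OC)c1C | intermediate
6 | (2-lithio-3,5-dimethoxy-4-methylphenoxy)trimethylsilane | COc1cc(O[Si](C)(C)C)c([Li])c(OC)c1C | intermediate
7 | lithium 3,5-dimethoxy-4-methyl-2-(trimethylsilyl)phenoxide | COc1cc([O-])c([Si](C)(C)C)c(OC)c1C.[Li+] | intermediate
8 | 3,5-dimethoxy-4-methyl-2-(trimethylsilyl)phenyl trifluoromethanesulfonate | COc1cc(OS(=O)(=O)C(F)(F)F)c([Si](C)(C)C)c(OC)c1C | intermediate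
9 | propionic acid | CCC(=O)O | starting material
10 | 3,5-dimethoxy-4-methylbenzyne (1,2-didehydro-3,5-dimethoxy-4-methylbenzene) | COC1=C(C)C(OC)=CC#C1 | intermediate
11 | cesium 2,4-dimethoxy-3-methyl-6-(propanoyloxy)benzen-1-ide (2-cesio-3,5-dimethoxy-4-methylphenyl propanoate) | CCC(=O)Oc1cc(OC)c(C)c(OC)[c-]1.[Cs+] | intermediate
12 | 1-(6-hydroxy-2,4-dimethoxy-3-methylphenyl)propan-1-one | CCC(=O)c1c(O)cc(OC)c(C)c1OC | intermediate
13 | 1-(2,6-dihydroxy-4-methoxy-3-methylphenyl)propan-1-one | CCC(=O)c1c(O)cc(OC)c(C)c1O | intermediate
14 | 2,4,6-trihydroxytoluene (2-methylbenzene-1,3,5-triol) | Cc1c(O)cc(O)cc1O | starting material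
15 | 1-(2,4,6-trihydroxy-3-methylphenyl)propan-1-one | CCC(=O)c1c(O)cc(O)c(C)c1O | intermediate
16 | 1-[3-[(dimethylamino)methyl]-2,4,6-trihydroxy-5-methylphenyl]propan-1-one | CCC(=O)c1c(O)c(C)c(O)c(CN(C)C)c1O | intermediate
17 | 3,5-dihydroxy-2-methyl-6-methylidene-4-propanoylcyclohexa-2,4-dien-1-one | CCC(=O)C1=C(O)C(=C)C(=O)C(C)=C1O | intermediate
18 | 1-[3-[(2,4-dihydroxy-6-methoxy-5-methyl-3-propanoylphenyl)methyl]-2,4,6-trihydroxy-5-methylphenyl]propan-1-one | CCC(=O)c1c(O)c(C)c(O)c(Cc2c(O)c(C(=O)CC)c(O)c(C)c2OC)c1O | target

**Step count**
Total: 8 steps. Longest linear sequence: 6 steps (steps 1, 2, 3, 4, 5 and 8); steps 6 and 7 form the two-step side branch to 16.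

**Steps most likely to fail**

Step 4. The aryl anion may be protonated by the acid or by traces of water before it can transfer the acyl group, so that only O-arylation takes place. Alternatively, the crowded anion between the methoxyl and the ester may add to the carbonyl too slowly, and the aryne is then consumed by the product phenoxide. The fallback leaves the aryne route and sets out from phenol 3. Acylation on oxygen (propionyl chloride, Et3N, CH2Cl2) should give 3,5-dimethoxy-4-methylphenyl propanoate F1. A Lewis-acid Fries rearrangement (BF3·OEt2, 90 °C) should then move the acyl group to carbon. The para position is blocked by the methyl group and the two ortho positions are equivalent, so only one ketone can form, and the route is rejoined at 12.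

Step 8. The methylene bridge may exchange between the rings through reversible release of quinone methides, which would lead to symmetrical dimers, and the Mannich base may lose its aminomethyl group by a retro-Mannich process before coupling. The fallback reverses the roles of the two rings and sets out from 13. Aminomethylation (aq. CH2O, aq. Me2NH, EtOH) should give 1-[3-[(dimethylamino)methyl]-2,6-dihydroxy-4-methoxy-5-methylphenyl]propan-1-one F2. Heating F2 in 1,4-dioxane with an excess of the cheap, more nucleophilic ketone 15 should release 3-hydroxy-5-methoxy-4-methyl-6-methylidene-2-propanoylcyclohexa-2,4-dien-1-one F3, which 15 traps at its free position. The route is rejoined at 18.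

Step 3. The silyl shift from oxygen to carbon may be incomplete, the aryllithium may be quenched before migration, and sulfonylation of the hindered phenoxide may be slow. The fallback replaces halogen–metal exchange by directed ortho-metalation; it sets out from phenol 3 and makes step 2 unnecessary. Carbamoylation (ClCONEt2, NaH, THF) should give 3,5-dimethoxy-4-methylphenyl N,N-diethylcarbamate F4. Lithiation between the carbamate and the methoxyl (s-BuLi, TMEDA, THF, −78 °C) and quenching with TMSCl should give 3,5-dimethoxy-4-methyl-2-(trimethylsilyl)phenyl N,N-diethylcarbamate F5. Reductive removal of the carbamate (LiAlH4, THF, reflux) should give 3,5-dimethoxy-4-methyl-2-(trimethylsilyl)phenol F6. Sulfonylation (Tf2O, pyridine, CH2Cl2, 0 °C) rejoins the route at 8.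

**Further compounds**
F1 | step 4 | 3,5-dimethoxy-4-methylphenyl propanoate | CCC(=O)Oc1cc(OC)c(C)c(OC)c1
F2 | step 8 | 1-[3-[(dimethylamino)methyl]-2,6-dihydroxy-4-methoxy-5-methylphenyl]propan-1-one | CCC(=O)c1c(O)c(CN(C)C)c(OC)c(C)c1O
F3 | step 8 | 3-hydroxy-5-methoxy-4-methyl-6-methylidene-2-propanoylcyclohexa-2,4-dien-1-one | CCC(=O)C1=C(O)C(C)=C(OC)C(=C)C1=O
F4 | step 3 | 3,5-dimethoxy-4-methylphenyl N,N-diethylcarbamate | CCN(CC)C(=O)Oc1cc(OC)c(C)c(OC)c1
F5 | step 3 | 3,5-dimethoxy-4-methyl-2-(trimethylsilyl)phenyl N,N-diethylcarbamate | CCN(CC)C(=O)Oc1cc(OC)c(C)c(OC)c1[Si](C)(C)C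
F6 | step 3 | 3,5-dimethoxy-4-methyl-2-(trimethylsilyl)phenol | COc1cc(O)c([Si](C)(C)C)c(OC)c1C
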